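**Retrosynthetic overview**

1. The strategy rests on the 1,4-dicarbonyl unit of the target: the ring-A ketone carbon C9 and chromone C4 are linked through the stereocentre Cα and C3, and each sits on a resorcinol-type ring ortho to a phenolic oxygen (ring A 2'-OH; chromone O1). This is a 2-substituted succinyl unit held between two aryloxy groups.
2. Target 23 ⇒ tris-benzyl ether 22 ⇒ diketone 20: the C2 methine is inserted at the C3 methylene and O1–C2 is closed. The pyranone ring of the chromone is the only ring made, and it is made last.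
3. 20 ⇒ mixed diaryl succinate 18 by a twofold halogen–lithium-triggered O→C acyl shift (C9–C1' on ring A, C4–C4a on ring B). Both aryl rings enter as the bromophenols 12 and 16.
4. 18 ⇒ half-ester 11 by two successive aryl esterifications. 11 ⇒ auxiliary-controlled alkylation of a 3,3-diarylpropanoyl imide with tert-butyl bromoacetate (sets Cα); the imide comes from copper-catalysed aryl-Grignard addition to a cinnamoyl imide.

Key step: step 9

Assumption: Cα is (R) in the target and in 21–23 and carries the descriptor (S) in 9–20 only because the CIP rank of the C3 substituent changes; the spatial arrangement is the same throughout. Acid 1 and Grignard solution 5 are taken as purchased.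

**Route**

Step 1
Reactants: 1 (E)-3-[4-(benzyloxy)phenyl]prop-2-enoic acid; 2 (S)-4-benzyl-1,3-oxazolidin-2-one
Product: 4 (4S)-4-benzyl-3-[(E)-3-(4-benzyloxyphenyl)prop-2-enoyl]-1,3-oxazolidin-2-one, via mixed pivalic anhydride 3 (not isolated)
Conditions: t-BuCOCl, Et3N, THF, −20 °C; then 2, LiCl, −20 °C → rt
Reagents that add atoms: none
Why: Mixed-anhydride N-acylation of the oxazolidinone, in which the LiCl-activated carbamate nitrogen attacks the less hindered cinnamoyl carbonyl of the pivalic anhydride; no stereocenter is formed.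

Step 2
Reactants: 4 (4S)-4-benzyl-3-[(E)-3-(4-benzyloxyphenyl)prop-2-enoyl]-1,3-oxazolidin-2-one; 5 4-(benzyloxy)phenylmagnesium bromide
Product: 6 (4S)-4-benzyl-3-[3,3-bis(4-benzyloxyphenyl)propanoyl]-1,3-oxazolidin-2-one
Conditions: 5 (2.5 equiv), CuBr·SMe2 (0.3 equiv), THF/Me2S, −40 → 0 °C; then aq. NH4Cl
Reagents that add atoms: none
Why: Copper-catalysed conjugate (Michael) addition of an aryl Grignard reagent to a chelated N-enoyl imide should proceed cleanly in the 1,4-sense, and the new benzhydryl carbon bears two identical aryl groups and so is not a stereocenter.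

Step 3
Reactants: 6 (4S)-4-benzyl-3-[3,3-bis(4-benzyloxyphenyl)propanoyl]-1,3-oxazolidin-2-one; 7 tert-butyl bromoacetate
Product: 9 tert-butyl (3S)-3-{[(4S)-4-benzyl-2-oxo-1,3-oxazolidin-3-yl]carbonyl}-4,4-bis(4-benzyloxyphenyl)butanoate, via sodium Z-enolate 8 (not isolated)
Conditions: NaN(SiMe3)2, THF, −78 °C; then 7, −78 → −40 °C
Reagents that add atoms: none
Why: Evans asymmetric alkylation, in which the chelated Z-enolate is shielded on one face by the C4 benzyl group of the auxiliary and the reactive bromoacetate enters from the opposite face; this should set Cα as (S), the arrangement that becomes (R) in the target.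

Step 4
Reactants: 9 tert-butyl (3S)-3-{[(4S)-4-benzyl-2-oxo-1,3-oxazolidin-3-yl]carbonyl}-4,4-bis(4-benzyloxyphenyl)butanoate
Product: 11 (2S)-2-[bis(4-benzyloxyphenyl)methyl]-4-tert-butoxy-4-oxobutanoic acid, via peroxy acid 10 (not isolated)
Conditions: LiOH, H2O2, THF/H2O, 0 °C; then aq. Na2SO3; then 1 M HCl to pH 3, 0 °C
Reagents that add atoms: hydrogen peroxide, OO
Why: Hydroperoxide cleavage of the imide (LiOOH), in which the small α-nucleophile attacks the exocyclic carbonyl selectively even in a hindered acyl group, should leave the tert-butyl ester and Cα untouched; sulfite reduces the peroxy acid to the acid.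

Step 5
Reactants: 11 (2S)-2-[bis(4-benzyloxyphenyl)methyl]-4-tert-butoxy-4-oxobutanoic acid; 12 2-bromo-5-methoxyphenol
Product: 13 1-(2-bromo-5-methoxyphenyl) 4-tert-butyl (2S)-2-[bis(4-benzyloxyphenyl)methyl]butanedioate
Conditions: i-PrN=C=Ni-Pr, DMAP, CH2Cl2, 0 °C → rt
Reagents that add atoms: none
Why: Steglich esterification (carbodiimide activation, acyl transfer through the acylpyridinium) is the standard way to make aryl esters of branched acids, and Cα, which has no aryl or N-acyl activation, should be captured by the phenol faster than it enolises.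

Step 6
Reactants: 13 1-(2-bromo-5-methoxyphenyl) 4-tert-butyl (2S)-2-[bis(4-benzyloxyphenyl)methyl]butanedioate
Product: 14 (3S)-4,4-bis(4-benzyloxyphenyl)-3-[(2-bromo-5-methoxyphenoxy)carbonyl]butanoic acid
Conditions: CF3CO2H/CH2Cl2 (1:4), 0 °C → rt; evaporation from toluene
Reagents that add atoms: none
Why: Acidolysis of the tert-butyl ester (alkyl–oxygen cleavage through the tert-butyl cation) should spare the aryl ester, the aryl bromide and the benzyl ethers, and the absence of base keeps the freed acid from closing onto the aryl ester as a succinic anhydride.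

Step 7
Reactants: 15 4-bromobenzene-1,3-diol (4-bromoresorcinol)
Product: 16 5-(benzyloxy)-2-bromophenol
Conditions: BnBr (1.0 equiv), K2CO3, acetone, rt; chromatography
Reagents that add atoms: benzyl bromide, BrCc1ccccc1
Why: Williamson ether synthesis under equilibrating carbonate conditions, in which the hydroxyl para to bromine is the less hindered and its phenoxide the more nucleophilic, should favour 16, and the regioisomer and the bis-ether are removed by chromatography.

Step 8
Reactants: 14 (3S)-4,4-bis(4-benzyloxyphenyl)-3-[(2-bromo-5-methoxyphenoxy)carbonyl]butanoic acid; 16 5-(benzyloxy)-2-bromophenol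
Product: 18 4-[5-(benzyloxy)-2-bromophenyl] 1-(2-bromo-5-methoxyphenyl) (2S)-2-[bis(4-benzyloxyphenyl)methyl]butanedioate, via acid chloride 17 (not isolated)
Conditions: (COCl)2, DMF (cat.), CH2Cl2, 0 °C → rt; evaporation; then 16, pyridine, CH2Cl2, 0 °C
Reagents that add atoms: none
Why: Acid chloride formation under acidic conditions followed by pyridine-mediated O-acylation of the phenol never exposes a carboxylate beside the C1 aryl ester, so anhydride formation and scrambling of the two aryloxy groups is avoided, and Cα lies β to the reacting carbonyl and is not at risk.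

Step 9
Reactants: 18 4-[5-(benzyloxy)-2-bromophenyl] 1-(2-bromo-5-methoxyphenyl) (2S)-2-[bis(4-benzyloxyphenyl)methyl]butanedioate
Product: 20 (2S)-2-[bis(4-benzyloxyphenyl)methyl]-4-[4-(benzyloxy)-2-hydroxyphenyl]-1-(2-hydroxy-4-methoxyphenyl)butane-1,4-dione, via bis(aryllithium) 19 (not isolated)
Conditions: t-BuLi (4.2 equiv), THF/Et2O/pentane (4:1:1), −100 °C; then AcOH, −100 → −78 °C
Reagents that add atoms: none
Why: Bromine–lithium exchange with t-BuLi at −100 °C is faster than addition to or deprotonation of the aryl esters (two equivalents per bromide, the second destroying t-BuBr) and gives bis(aryllithium) 19; each carbanion, held against the carbonyl of its own ester by Li···O=C coordination, adds through a four-centre transition state and the tetrahedral intermediate collapses with C–O cleavage to a lithium ortho-acylphenoxide, which forms C9–C1' on ring A and C4–C4a on ring B. The closest known reaction type is the anionic Fries rearrangement (1,3 O→C acyl shift) of ortho-haloaryl esters triggered by halogen–lithium exchange, run here at both ends of one succinate. No ring is closed and no stereocenter is created; Cα is carried through unchanged. Regiochemistry is fixed by the bromine positions, which place each acyl group ortho to the former ester oxygen and para to the ether oxygen (2-hydroxy-4-methoxy on ring A, 2-hydroxy-4-benzyloxy on ring B). Site selectivity, each aryllithium taking its own carbonyl and not the distal one (seven-membered transition state), is secured by the precoordination, and the ketones once formed are masked as chelated lithium phenoxides that resist further attack. Integrity of Cα requires the acyl transfer to outrun deprotonation at Cα–H and C3–H2 (which would expel aryloxide as a ketene), which the low temperature, the α-branching and the intramolecular nature of the transfer favour; cold acetic acid then releases 20.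

Step 10
Reactants: 20 (2S)-2-[bis(4-benzyloxyphenyl)methyl]-4-[4-(benzyloxy)-2-hydroxyphenyl]-1-(2-hydroxy-4-methoxyphenyl)butane-1,4-dione
Product: 22 7-(benzyloxy)-3-[(2R)-1,1-bis(4-benzyloxyphenyl)-3-(2-hydroxy-4-methoxyphenyl)-3-oxopropan-2-yl]-4H-chromen-4-one, via enaminone 21 (not isolated)
Conditions: Me2NCH(OMe)2 (5 equiv), PhMe, 80 °C; then AcOH, rt
Reagents that add atoms: N,N-dimethylformamide dimethyl acetal, COC(OC)N(C)C
Why: Enaminone formation and cyclocondensation (the amide-acetal chromone synthesis) can occur only at the C3 methylene, which has the two hydrogens needed, and the ring-B phenol then closes the pyranone ring by oxa-Michael addition–elimination with loss of dimethylamine; the Cα methine cannot condense and should keep its configuration as long as the hindered ring-A ketone is not enolised.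

Step 11
Reactants: 22 7-(benzyloxy)-3-[(2R)-1,1-bis(4-benzyloxyphenyl)-3-(2-hydroxy-4-methoxyphenyl)-3-oxopropan-2-yl]-4H-chromen-4-one
Product: 23 7-hydroxy-3-[(2R)-1,1-bis(4-hydroxyphenyl)-3-(2-hydroxy-4-methoxyphenyl)-3-oxopropan-2-yl]-4H-chromen-4-one
Conditions: BCl3 (1 M in CH2Cl2), C6HMe5, CH2Cl2, −78 °C; then H2O
Reagents that add atoms: none
Why: Lewis-acid debenzylation with a cation scavenger should cleave the three benzyl aryl ethers at low temperature, while the ring-A methoxy group, which is para and not ortho to the carbonyl and so not chelation-activated, survives; pentamethylbenzene traps the benzyl cation and no base is present to enolise Cα.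

**Compound list**

1 | (E)-3-[4-(benzyloxy)phenyl]prop-2-enoic acid | OC(=O)/C=C/c1ccc(OCc2ccccc2)cc1 | starting material
2 | (S)-4-benzyl-1,3-oxazolidin-2-one | O=C1N[C@@H](Cc2ccccc2)CO1 | starting material
3 | mixed anhydride of 1 with pivalic acid | CC(C)(C)C(=O)OC(=O)/C=C/c1ccc(OCc2ccccc2)cc1 | intermediate
4 | (4S)-4-benzyl-3-[(E)-3-(4-benzyloxyphenyl)prop-2-enoyl]-1,3-oxazolidin-2-one | O=C1OC[C@H](Cc2ccccc2)N1C(=O)/C=C/c1ccc(OCc2ccccc2)cc1 | intermediate
5 | 4-(benzyloxy)phenylmagnesium bromide | Br[Mg]c1ccc(OCc2ccccc2)cc1 | starting material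
6 | (4S)-4-benzyl-3-[3,3-bis(4-benzyloxyphenyl)propanoyl]-1,3-oxazolidin-2-one | O=C1OC[C@H](Cc2ccccc2)N1C(=O)CC(c1ccc(OCc2ccccc2)cc1)c1ccc(OCc2ccccc2)cc1 | intermediate
7 | tert-butyl bromoacetate | CC(C)(C)OC(=O)CBr | starting material
8 | sodium (Z)-enolate of 6 | [Na]O/C(=C\C(c1ccc(OCc2ccccc2)cc1)c1ccc(OCc2ccccc2)cc1)N1C(=O)OC[C@@H]1Cc1ccccc1 | intermediate
9 | tert-butyl (3S)-3-{[(4S)-4-benzyl-2-oxo-1,3-oxazolidin-3-yl]carbonyl}-4,4-bis(4-benzyloxyphenyl)butanoate | O=C1OC[C@H](Cc2ccccc2)N1C(=O)[C@@H](CC(=O)OC(C)(C)C)C(c1ccc(OCc2ccccc2)cc1)c1ccc(OCc2ccccc2)cc1 | intermediate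
10 | (2S)-2-[bis(4-benzyloxyphenyl)methyl]-4-tert-butoxy-4-oxobutaneperoxoic acid (formed as its lithium salt) | OOC(=O)[C@@H](CC(=O)OC(C)(C)C)C(c1ccc(OCc2ccccc2)cc1)c1ccc(OCc2ccccc2)cc1 | intermediate
11 | (2S)-2-[bis(4-benzyloxyphenyl)methyl]-4-tert-butoxy-4-oxobutanoic acid | OC(=O)[C@@H](CC(=O)OC(C)(C)C)C(c1ccc(OCc2ccccc2)cc1)c1ccc(OCc2ccccc2)cc1 | intermediate
12 | 2-bromo-5-methoxyphenol | COc1ccc(Br)c(O)c1 | starting material
13 | 1-(2-bromo-5-methoxyphenyl) 4-tert-butyl (2S)-2-[bis(4-benzyloxyphenyl)methyl]butanedioate | COc1ccc(Br)c(OC(=O)[C@@H](CC(=O)OC(C)(C)C)C(c2ccc(OCc3ccccc3)cc2)c2ccc(OCc3ccccc3)cc2)c1 | intermediate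
14 | (3S)-4,4-bis(4-benzyloxyphenyl)-3-[(2-bromo-5-methoxyphenoxy)carbonyl]butanoic acid | COc1ccc(Br)c(OC(=O)[C@@H](CC(=O)O)C(c2ccc(OCc3ccccc3)cc2)c2ccc(OCc3ccccc3)cc2)c1 | intermediate
15 | 4-bromobenzene-1,3-diol (4-bromoresorcinol) | Oc1ccc(Br)c(O)c1 | starting material
16 | 5-(benzyloxy)-2-bromophenol | Oc1cc(OCc2ccccc2)ccc1Br | intermediate
17 | 2-bromo-5-methoxyphenyl (2S)-2-[bis(4-benzyloxyphenyl)methyl]-4-chloro-4-oxobutanoate | COc1ccc(Br)c(OC(=O)[C@@H](CC(=O)Cl)C(c2ccc(OCc3ccccc3)cc2)c2ccc(OCc3ccccc3)cc2)c1 | intermediate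
18 | 4-[5-(benzyloxy)-2-bromophenyl] 1-(2-bromo-5-methoxyphenyl) (2S)-2-[bis(4-benzyloxyphenyl)methyl]butanedioate | COc1ccc(Br)c(OC(=O)[C@@H](CC(=O)Oc2cc(OCc3ccccc3)ccc2Br)C(c2ccc(OCc3ccccc3)cc2)c2ccc(OCc3ccccc3)cc2)c1 | intermediate
19 | bis(aryllithium) from 18 (lithium in place of each bromine) | COc1ccc([Li])c(OC(=O)[C@@H](CC(=O)Oc2cc(OCc3ccccc3)ccc2[Li])C(c2ccc(OCc3ccccc3)cc2)c2ccc(OCc3ccccc3)cc2)c1 | intermediate
20 | (2S)-2-[bis(4-benzyloxyphenyl)methyl]-4-[4-(benzyloxy)-2-hydroxyphenyl]-1-(2-hydroxy-4-methoxyphenyl)butane-1,4-dione | COc1ccc(C(=O)[C@@H](CC(=O)c2ccc(OCc3ccccc3)cc2O)C(c2ccc(OCc3ccccc3)cc2)c2ccc(OCc3ccccc3)cc2)c(O)c1 | intermediate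
21 | (3R)-3-[bis(4-benzyloxyphenyl)methyl]-1-[4-(benzyloxy)-2-hydroxyphenyl]-2-[(dimethylamino)methylidene]-4-(2-hydroxy-4-methoxyphenyl)butane-1,4-dione | COc1ccc(C(=O)[C@@H](C(=CN(C)C)C(=O)c2ccc(OCc3ccccc3)cc2O)C(c2ccc(OCc3ccccc3)cc2)c2ccc(OCc3ccccc3)cc2)c(O)c1 | intermediate
22 | 7-(benzyloxy)-3-[(2R)-1,1-bis(4-benzyloxyphenyl)-3-(2-hydroxy-4-methoxyphenyl)-3-oxopropan-2-yl]-4H-chromen-4-one | COc1ccc(C(=O)[C@@H](c2coc3cc(OCc4ccccc4)ccc3c2=O)C(c2ccc(OCc3ccccc3)cc2)c2ccc(OCc3ccccc3)cc2)c(O)c1 | intermediate
23 | 7-hydroxy-3-[(2R)-1,1-bis(4-hydroxyphenyl)-3-(2-hydroxy-4-methoxyphenyl)-3-oxopropan-2-yl]-4H-chromen-4-one (CNP0178475.1) | COc1ccc(C(=O)[C@@H](c2coc3cc(O)ccc3c2=O)C(c2ccc(O)cc2)c2ccc(O)cc2)c(O)c1 | target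

**Step count and risks**

Total step count: 11. Longest linear sequence: 10 steps (steps 1–6 and 8–11); step 7 is a one-step branch.

Steps most likely to fail:

Step 9. The aryllithiums or t-BuLi may deprotonate Cα–H or C3–H2 and the ester enolates then expel aryloxide as ketenes. An aryllithium may attack the distal carbonyl, t-BuLi may add to the first-formed ketone, and Cα may partly epimerise. The fallback sets out from 14 and returns at 20. It builds the two aryl ketones one after the other by intermolecular additions of O-protected aryllithiums, each at a stage where the other end is below the ketone oxidation level. BH3·SMe2 (THF, 0 °C) reduces the free acid of 14 to hydroxy ester F1, which closes with Et3N at rt, expelling 12, to lactone F2. Phenol 12 is protected (MeOCH2Cl, i-Pr2NEt) as 1-bromo-4-methoxy-2-(methoxymethoxy)benzene F3. Bromine–lithium exchange of F3 (n-BuLi, THF, −78 °C) and addition to F2 should stop at the lactolate stage and give hydroxy ketone F4 (in equilibrium with its lactol). Dess–Martin oxidation gives keto aldehyde F5. Phenol 16 is protected in the same way as 4-(benzyloxy)-1-bromo-2-(methoxymethoxy)benzene F6, whose aryllithium (n-BuLi, −78 °C) should add to the aldehyde of F5 in preference to the hindered, α-branched ketone, to give carbinol F7 as a mixture at the new carbinol carbon. A second Dess–Martin oxidation gives the bis(methoxymethyl) diketone F8. Mild acetal cleavage (HCl, MeOH/THF, rt, short enough to keep the 1,4-diketone from closing to a furan) gives 20.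

Step 10. Condensation at the hindered C3 methylene may be slow, prolonged heating with the acetal may O-methylate the ring-A phenol, and the basic medium may enolise the ring-A ketone towards Cα and erode the configuration. The fallback sets out from 20 and returns at 22. It replaces the thermal amide-acetal condensation by an acid-side Vilsmeier-type formylation of a boron chelate. BF3·OEt2 converts both ortho-hydroxyaryl ketones into the bis(difluoroboron) chelate F9, in which C3–H2 is activated without base and both carbonyl oxygens are tied up, which should also disfavour Paal–Knorr furan formation. DMF/MeSO2Cl at 50–60 °C then formylates C3, and ring closure with loss of the ring-B boron gives the chromone difluoroboron chelate F10, which aqueous NaOAc/MeOH hydrolyses to 22.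

Step 5. Acyl transfer from the hindered acylpyridinium to the ortho-bromophenol may be slow, which would allow N-acylurea formation and epimerisation of Cα through a ketene. The fallback sets out from 11 and returns at 13. It makes the ester C–O bond from the aryl side, so the hindered carboxyl carbon is never activated. Commercial 1-bromo-2-iodo-4-methoxybenzene is oxidised (mCPBA, TsOH·H2O) and trapped with 1,3,5-trimethoxybenzene to give (2-bromo-5-methoxyphenyl)(2,4,6-trimethoxyphenyl)iodonium tosylate F11. The potassium salt of 11 (KOt-Bu, toluene, 80–110 °C) is O-arylated by F11 with transfer of the bromoaryl group, the trimethoxyphenyl group being the ligand that stays on iodine, to give 13.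

**Further compounds**

F1 | step 9 | 2-bromo-5-methoxyphenyl (2S)-2-[bis(4-benzyloxyphenyl)methyl]-4-hydroxybutanoate | COc1ccc(Br)c(OC(=O)[C@@H](CCO)C(c2ccc(OCc3ccccc3)cc2)c2ccc(OCc3ccccc3)cc2)c1
F2 | step 9 | (3S)-3-[bis(4-benzyloxyphenyl)methyl]oxolan-2-one | O=C1OCC[C@H]1C(c2ccc(OCc3ccccc3)cc2)c2ccc(OCc3ccccc3)cc2
F3 | step 9 | 1-bromo-4-methoxy-2-(methoxymethoxy)benzene | COCOc1cc(OC)ccc1Br
F4 | step 9 | (2S)-2-[bis(4-benzyloxyphenyl)methyl]-4-hydroxy-1-[4-methoxy-2-(methoxymethoxy)phenyl]butan-1-one | COCOc1cc(OC)ccc1C(=O)[C@@H](CCO)C(c1ccc(OCc2ccccc2)cc1)c1ccc(OCc2ccccc2)cc1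
F5 | step 9 | (3S)-3-[bis(4-benzyloxyphenyl)methyl]-4-[4-methoxy-2-(methoxymethoxy)phenyl]-4-oxobutanal | COCOc1cc(OC)ccc1C(=O)[C@@H](CC=O)C(c1ccc(OCc2ccccc2)cc1)c1ccc(OCc2ccccc2)cc1
F6 | step 9 | 4-(benzyloxy)-1-bromo-2-(methoxymethoxy)benzene | COCOc1cc(OCc2ccccc2)ccc1Br
F7 | step 9 | (2S)-2-[bis(4-benzyloxyphenyl)methyl]-4-[4-(benzyloxy)-2-(methoxymethoxy)phenyl]-4-hydroxy-1-[4-methoxy-2-(methoxymethoxy)phenyl]butan-1-one, both C4 epimers | COCOc1cc(OC)ccc1C(=O)[C@@H](CC(O)c1ccc(OCc2ccccc2)cc1OCOC)C(c1ccc(OCc2ccccc2)cc1)c1ccc(OCc2ccccc2)cc1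
F8 | step 9 | (2S)-2-[bis(4-benzyloxyphenyl)methyl]-4-[4-(benzyloxy)-2-(methoxymethoxy)phenyl]-1-[4-methoxy-2-(methoxymethoxy)phenyl]butane-1,4-dione | COCOc1cc(OC)ccc1C(=O)[C@@H](CC(=O)c1ccc(OCc2ccccc2)cc1OCOC)C(c1ccc(OCc2ccccc2)cc1)c1ccc(OCc2ccccc2)cc1
F9 | step 10 | bis(difluoroboron) chelate of 20 (each ortho-hydroxyaryl ketone bound as an O–BF2–O six-membered chelate) | COc1ccc2c(c1)O[B-](F)(F)[O+]=C2[C@@H](CC1=[O+][B-](F)(F)Oc3cc(OCc4ccccc4)ccc31)C(c1ccc(OCc2ccccc2)cc1)c1ccc(OCc2ccccc2)cc1
F10 | step 10 | ring-A difluoroboron chelate of 22 | COc1ccc2c(c1)O[B-](F)(F)[O+]=C2[C@@H](c1coc2cc(OCc3ccccc3)ccc2c1=O)C(c1ccc(OCc2ccccc2)cc1)c1ccc(OCc2ccccc2)cc1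
F11 | step 5 | (2-bromo-5-methoxyphenyl)(2,4,6-trimethoxyphenyl)iodonium 4-methylbenzenesulfonate | COc1ccc(Br)c([I+]c2c(OC)cc(OC)cc2OC)c1.Cc1ccc(S(=O)(=O)[O-])cc1
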